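**Retrosynthetic overview**

1. The target comes from a seco-alcohol by acetylation at C3 and Swern oxidation of a C1 triethylsilyl ether; the seco-alcohol comes from one epoxy-polyene in a single flask.
2. Key step: Lewis-acid opening of a (10S,11S) tetrasubstituted epoxide, closure of ring B (C6–C11) by the alkene of a preformed cyclohexene (ring A), then Grob cleavage of ring A (C2–C3) from the bicyclic C7 cation that iridal biosynthesis is presumed to pass through.
3. The epoxy-polyene is assembled on a 2,3-dimethylpenta-2,4-dienol linchpin by two B-alkyl Suzuki couplings (ring A enol triflate; side-chain vinyl iodide) with a Sharpless epoxidation between them.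
4. Ring A comes from 2-methylcyclohexane-1,3-dione (hydroxymethylation, CBS desymmetrisation); the side chain from propargyl alcohol and geranyl chloride (carboalumination, allylbarium addition, CBS reduction).
5. Ring order: ring A is carried in from the commercial dione, ring B is formed in the key step, and ring A is opened in the same step; only ring B remains in the target.

Convention (one line): locants C1–C23 follow iridal numbering (C1 = CHO carbon, C3 = CH2OAc carbon, C6/C10/C11 = ring stereocentres, C16 = acetoxy carbinol); the target is read as (2Z,6R,10S,11S,14E,16R,18E).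

**Route**

Step 1
Reactants: 1 2-methylcyclohexane-1,3-dione; 2 formaldehyde (37% aqueous)
Product: 3 2-(hydroxymethyl)-2-methylcyclohexane-1,3-dione
Conditions: 37% aq. HCHO, H2O, rt
Reagents that add atoms: none
Why: Aldol hydroxymethylation of the acidic 1,3-dione at C2 installs the future C1 carbon on an achiral quaternary centre flanked by two enantiotopic carbonyls.

Step 2
Reactants: 3 2-(hydroxymethyl)-2-methylcyclohexane-1,3-dione
Product: 4 2-methyl-2-{[(triethylsilyl)oxy]methyl}cyclohexane-1,3-dione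
Conditions: Et3SiCl, imidazole, CH2Cl2, 0 °C
Reagents that add atoms: triethylsilyl chloride (CC[Si](Cl)(CC)CC)
Why: Silylation of the primary alcohol blocks retro-aldol cleavage and makes CH2OSiEt3 the larger of the two substituents on the quaternary carbon.

Step 3
Reactants: 4 2-methyl-2-{[(triethylsilyl)oxy]methyl}cyclohexane-1,3-dione
Product: 5 (2R,3R)-3-hydroxy-2-methyl-2-{[(triethylsilyl)oxy]methyl}cyclohexan-1-one
Conditions: (S)-Me-CBS oxazaborolidine (0.2 equiv), catecholborane, toluene, −78 °C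
Reagents that add atoms: none
Why: Corey–Bakshi–Shibata desymmetrising mono-reduction; the catalyst (quaternary carbon as the large group) gives the (3R)-carbinol and hydride attack anti to CH2OSiEt3 selects the carbonyl that puts OH cis to CH2OSiEt3, fixing the quaternary centre as (2R), with the minor trans isomer removed by chromatography.

Step 4
Reactants: 5 (2R,3R)-3-hydroxy-2-methyl-2-{[(triethylsilyl)oxy]methyl}cyclohexan-1-one
Product: 6 (2R,3R)-2-methyl-3-[(triethylsilyl)oxy]-2-{[(triethylsilyl)oxy]methyl}cyclohexan-1-one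
Conditions: Et3SiCl, imidazole, DMF, rt
Reagents that add atoms: triethylsilyl chloride (CC[Si](Cl)(CC)CC)
Why: Silyl protection of the secondary alcohol gives the ether oxygen that later acts as the electron donor in the fragmentation.

Step 5
Reactants: 6 (2R,3R)-2-methyl-3-[(triethylsilyl)oxy]-2-{[(triethylsilyl)oxy]methyl}cyclohexan-1-one
Product: 7 (5R,6R)-6-methyl-5-[(triethylsilyl)oxy]-6-{[(triethylsilyl)oxy]methyl}cyclohex-1-en-1-yl trifluoromethanesulfonate
Conditions: KN(SiMe3)2, THF, −78 °C; PhNTf2, −78 → 0 °C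
Reagents that add atoms: N-phenylbis(trifluoromethanesulfonimide) (O=S(=O)(N(c1ccccc1)S(=O)(=O)C(F)(F)F)C(F)(F)F)
Why: Enol triflate formation is regiospecific because the ketone can enolise only away from the quaternary carbon, and neither stereocentre is touched.

Step 6
Reactants: 8 methyl but-2-ynoate
Product: 10 methyl (2E)-2,3-dimethylpenta-2,4-dienoate, via alkenylcopper 9 (not isolated)
Conditions: CH2=CHMgBr, CuBr·SMe2 (1 equiv each), THF, −78 °C; then MeI, HMPA, −78 → −40 °C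
Reagents that add atoms: vinylmagnesium bromide (C=C[Mg]Br); iodomethane (CI)
Why: Syn carbocupration of the ynoate places vinyl and copper cis, and alkylation of the alkenylcopper with retention gives the tetrasubstituted alkene with vinyl trans to the ester (E).

Step 7
Reactants: 10 methyl (2E)-2,3-dimethylpenta-2,4-dienoate
Product: 11 (2E)-2,3-dimethylpenta-2,4-dien-1-ol
Conditions: i-Bu2AlH, CH2Cl2, −78 → 0 °C
Reagents that add atoms: none
Why: 1,2-Reduction of the conjugated ester by i-Bu2AlH gives the allylic alcohol without touching the alkene geometry.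

Step 8
Reactants: 11 (2E)-2,3-dimethylpenta-2,4-dien-1-ol; 7 (5R,6R)-6-methyl-5-[(triethylsilyl)oxy]-6-{[(triethylsilyl)oxy]methyl}cyclohex-1-en-1-yl trifluoromethanesulfonate
Product: 13 (2E)-2,3-dimethyl-5-[(5R,6R)-6-methyl-5-[(triethylsilyl)oxy]-6-{[(triethylsilyl)oxy]methyl}cyclohex-1-en-1-yl]pent-2-en-1-ol, via bis-boryl adduct 12 (not isolated)
Conditions: 9-BBN (2.2 equiv), THF, 0 °C → rt; then 7, Pd(dppf)Cl2 (5 mol%), aq. K3PO4, DMF, 60 °C
Reagents that add atoms: none
Why: 9-BBN adds only to the terminal vinyl carbon of the diene (the hydroxyl is capped as its borinate), and B-alkyl Suzuki–Miyaura coupling with the enol triflate forms C7–C8.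

Step 9
Reactants: 13 (2E)-2,3-dimethyl-5-[(5R,6R)-6-methyl-5-[(triethylsilyl)oxy]-6-{[(triethylsilyl)oxy]methyl}cyclohex-1-en-1-yl]pent-2-en-1-ol
Product: 14 [(2S,3S)-2,3-dimethyl-3-{2-[(5R,6R)-6-methyl-5-[(triethylsilyl)oxy]-6-{[(triethylsilyl)oxy]methyl}cyclohex-1-en-1-yl]ethyl}oxiran-2-yl]methanol
Conditions: Ti(OiPr)4 (cat.), L-(+)-diisopropyl tartrate, t-BuOOH, 4 Å MS, CH2Cl2, −20 °C
Reagents that add atoms: tert-butyl hydroperoxide (CC(C)(C)OO)
Why: Sharpless asymmetric epoxidation touches only the allylic alcohol and, with the L-tartrate, delivers oxygen to the same face as in geraniol, setting the (S,S) trans-epoxide that becomes C10 and C11.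

Step 10
Reactants: 14 [(2S,3S)-2,3-dimethyl-3-{2-[(5R,6R)-6-methyl-5-[(triethylsilyl)oxy]-6-{[(triethylsilyl)oxy]methyl}cyclohex-1-en-1-yl]ethyl}oxiran-2-yl]methanol
Product: 15 (2R,3S)-2,3-dimethyl-3-{2-[(5R,6R)-6-methyl-5-[(triethylsilyl)oxy]-6-{[(triethylsilyl)oxy]methyl}cyclohex-1-en-1-yl]ethyl}oxirane-2-carbaldehyde
Conditions: Dess–Martin periodinane, NaHCO3, CH2Cl2, 0 °C → rt
Reagents that add atoms: none
Why: Buffered Dess–Martin oxidation gives the non-enolisable epoxy aldehyde without opening the acid-sensitive epoxide (the descriptor at C2 changes by priority only).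

Step 11
Reactants: 15 (2R,3S)-2,3-dimethyl-3-{2-[(5R,6R)-6-methyl-5-[(triethylsilyl)oxy]-6-{[(triethylsilyl)oxy]methyl}cyclohex-1-en-1-yl]ethyl}oxirane-2-carbaldehyde
Product: 16 (2S,3S)-2-ethenyl-2,3-dimethyl-3-{2-[(5R,6R)-6-methyl-5-[(triethylsilyl)oxy]-6-{[(triethylsilyl)oxy]methyl}cyclohex-1-en-1-yl]ethyl}oxirane
Conditions: Ph3PCH3Br, KN(SiMe3)2, THF, 0 °C; then 15, −78 → 0 °C
Reagents that add atoms: methyltriphenylphosphonium bromide (C[P+](c1ccccc1)(c1ccccc1)c1ccccc1.[Br-])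
Why: Wittig methylenation adds C13 and gives the terminal alkene needed for the second hydroboration.

Step 12
Reactants: 17 prop-2-yn-1-ol
Product: 19 (2E)-3-iodo-2-methylprop-2-en-1-ol, via alkenylalane 18 (not isolated)
Conditions: Me3Al (3 equiv), Cp2ZrCl2 (0.25 equiv), CH2Cl2, 0 °C → rt; then I2, THF, −30 → 0 °C
Reagents that add atoms: trimethylaluminium (C[Al](C)C); iodine (II)
Why: Negishi zirconium-catalysed syn carboalumination puts methyl on the internal and aluminium on the terminal carbon, and iodinolysis with retention gives the (E)-vinyl iodide.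

Step 13
Reactants: 19 (2E)-3-iodo-2-methylprop-2-en-1-ol
Product: 20 (2E)-3-iodo-2-methylprop-2-enal
Conditions: MnO2, CH2Cl2, rt
Reagents that add atoms: none
Why: MnO2 oxidises the allylic alcohol to the enal without isomerising the vinyl iodide.

Step 14
Reactants: 20 (2E)-3-iodo-2-methylprop-2-enal; 21 geranyl chloride [(2E)-1-chloro-3,7-dimethylocta-2,6-diene]
Product: 23 (1E,5E)-1-iodo-2,6,10-trimethylundeca-1,5,9-trien-3-ol as the racemate, via geranylbarium chloride 22 (not isolated)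
Conditions: BaI2, lithium biphenylide (2 equiv), THF, rt; then 21, −78 °C; then 20, −78 °C
Reagents that add atoms: none
Why: Yamamoto allylbarium addition takes place at the α-carbon of the geranyl unit with retention of the E alkene, giving the linear homoallylic alcohol by 1,2-addition to the enal.

Step 15
Reactants: 23 (1E,5E)-1-iodo-2,6,10-trimethylundeca-1,5,9-trien-3-ol (racemate)
Product: 24 (1E,5E)-1-iodo-2,6,10-trimethylundeca-1,5,9-trien-3-one
Conditions: Dess–Martin periodinane, NaHCO3, CH2Cl2, 0 °C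
Reagents that add atoms: none
Why: Neutral Dess–Martin oxidation gives the enone without moving the skipped C5 alkene into conjugation.

Step 16
Reactants: 24 (1E,5E)-1-iodo-2,6,10-trimethylundeca-1,5,9-trien-3-one
Product: 25 (1E,3R,5E)-1-iodo-2,6,10-trimethylundeca-1,5,9-trien-3-ol
Conditions: (S)-Me-CBS oxazaborolidine (0.2 equiv), catecholborane, toluene, −78 °C
Reagents that add atoms: none
Why: CBS reduction of the α-methyl enone (alkenyl as the large group) sets the carbinol as R, which is C16 of the target.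

Step 17
Reactants: 25 (1E,3R,5E)-1-iodo-2,6,10-trimethylundeca-1,5,9-trien-3-ol
Product: 26 (1E,3R,5E)-1-iodo-2,6,10-trimethylundeca-1,5,9-trien-3-yl acetate
Conditions: Ac2O, pyridine, DMAP (cat.), CH2Cl2, 0 °C → rt
Reagents that add atoms: acetic anhydride (CC(=O)OC(C)=O)
Why: Acetylation installs the C16 acetate of the target early, where it also lowers the nucleophilicity of the neighbouring alkene for the key step.

Step 18
Reactants: 16 (2S,3S)-2-ethenyl-2,3-dimethyl-3-{2-[(5R,6R)-6-methyl-5-[(triethylsilyl)oxy]-6-{[(triethylsilyl)oxy]methyl}cyclohex-1-en-1-yl]ethyl}oxirane; 26 (1E,3R,5E)-1-iodo-2,6,10-trimethylundeca-1,5,9-trien-3-yl acetate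
Product: 28 (3E,5R,7E)-1-[(2S,3S)-2,3-dimethyl-3-{2-[(5R,6R)-6-methyl-5-[(triethylsilyl)oxy]-6-{[(triethylsilyl)oxy]methyl}cyclohex-1-en-1-yl]ethyl}oxiran-2-yl]-4,8,12-trimethyltrideca-3,7,11-trien-5-yl acetate, via alkylborane 27 (not isolated)
Conditions: 9-BBN (1.2 equiv), THF, 0 °C → rt; then 26, Pd(dppf)Cl2 (5 mol%), AsPh3, Cs2CO3, DMF/H2O, rt
Reagents that add atoms: none
Why: 9-BBN hydroborates only the monosubstituted vinyl group (the hindered epoxide oxygen and the trisubstituted ring alkene stay out), and B-alkyl Suzuki–Miyaura coupling with the vinyl iodide forms C13–C14 with retention of the E geometry.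

Step 19
Reactants: 28 (3E,5R,7E)-1-[(2S,3S)-2,3-dimethyl-3-{2-[(5R,6R)-6-methyl-5-[(triethylsilyl)oxy]-6-{[(triethylsilyl)oxy]methyl}cyclohex-1-en-1-yl]ethyl}oxiran-2-yl]-4,8,12-trimethyltrideca-3,7,11-trien-5-yl acetate
Product: 31 3-[(1R,2S,3S,6Z)-2-[(3E,5R,7E)-5-(acetyloxy)-4,8,12-trimethyltrideca-3,7,11-trien-1-yl]-3-hydroxy-2,3-dimethyl-6-{1-[(triethylsilyl)oxy]propan-2-ylidene}cyclohexyl]propan-1-ol, via bicyclic carbocation 29 (not isolated), via seco-aldehyde 30 (not isolated)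
Conditions: MeAlCl2 (3 equiv), CH2Cl2, −78 °C; then NaBH4, EtOH, −78 → 0 °C
Reagents that add atoms: none
Why: Proposed new method: the MeAlCl2-activated epoxide is opened with inversion at C11 by C6 of the ring A alkene through a chair (epoxide oxygen anti to the new bond, C6–H axial), which sets C6 (R), C10 (S) and C11 (S) from the (S,S)-epoxide and gives the bicyclic C7 cation; this cation has no low-energy outlet other than donation from the C3–OSiEt3 oxygen, which expels the C2–C3 bond (Grob, retro-Prins type) from the trans-fused chair in which C6–H and the C2–CH2OSiEt3 group are both axial, so CH2OSiEt3 ends cis to C6 (2Z) and C3 becomes an aldehyde that NaBH4 reduces in the same flask; the closest known chemistry is the Lewis-acid epoxy-olefin cyclisation of epoxy-polyenes and the cation-triggered Grob fragmentation of γ-oxygenated carbocations.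

Step 20
Reactants: 31 3-[(1R,2S,3S,6Z)-2-[(3E,5R,7E)-5-(acetyloxy)-4,8,12-trimethyltrideca-3,7,11-trien-1-yl]-3-hydroxy-2,3-dimethyl-6-{1-[(triethylsilyl)oxy]propan-2-ylidene}cyclohexyl]propan-1-ol
Product: 32 3-[(1R,2S,3S,6Z)-2-[(3E,5R,7E)-5-(acetyloxy)-4,8,12-trimethyltrideca-3,7,11-trien-1-yl]-3-hydroxy-2,3-dimethyl-6-{1-[(triethylsilyl)oxy]propan-2-ylidene}cyclohexyl]propyl acetate
Conditions: Ac2O, pyridine, CH2Cl2, 0 °C
Reagents that add atoms: acetic anhydride (CC(=O)OC(C)=O)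
Why: Acetylation without DMAP takes the primary C3 alcohol and leaves the hindered tertiary C10 alcohol free.

Step 21
Reactants: 32 3-[(1R,2S,3S,6Z)-2-[(3E,5R,7E)-5-(acetyloxy)-4,8,12-trimethyltrideca-3,7,11-trien-1-yl]-3-hydroxy-2,3-dimethyl-6-{1-[(triethylsilyl)oxy]propan-2-ylidene}cyclohexyl]propyl acetate
Product: 33 3-[(1R,2S,3S,6Z)-2-[(3E,5R,7E)-5-(acetyloxy)-4,8,12-trimethyltrideca-3,7,11-trien-1-yl]-3-hydroxy-2,3-dimethyl-6-(1-oxopropan-2-ylidene)cyclohexyl]propyl acetate (CNP0146964.1)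
Conditions: (COCl)2, DMSO, CH2Cl2, −78 → −40 °C; Et3N, −78 → 0 °C
Reagents that add atoms: none
Why: Swern conditions convert a primary (here allylic) triethylsilyl ether directly into the aldehyde, while the acetates, the tertiary alcohol and the alkene geometry are unaffected.

**Compound list**

1 | 2-methylcyclohexane-1,3-dione | CC1C(=O)CCCC1=O | starting material
2 | formaldehyde (37% aqueous) | C=O | starting material
3 | 2-(hydroxymethyl)-2-methylcyclohexane-1,3-dione | CC1(CO)C(=O)CCCC1=O | intermediate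
4 | 2-methyl-2-{[(triethylsilyl)oxy]methyl}cyclohexane-1,3-dione | CC[Si](CC)(CC)OCC1(C)C(=O)CCCC1=O | intermediate
5 | (2R,3R)-3-hydroxy-2-methyl-2-{[(triethylsilyl)oxy]methyl}cyclohexan-1-one | O=C1CCC[C@@H](O)[C@@]1(C)CO[Si](CC)(CC)CC | intermediate
6 | (2R,3R)-2-methyl-3-[(triethylsilyl)oxy]-2-{[(triethylsilyl)oxy]methyl}cyclohexan-1-one | O=C1CCC[C@@H](O[Si](CC)(CC)CC)[C@@]1(C)CO[Si](CC)(CC)CC | intermediate
7 | (5R,6R)-6-methyl-5-[(triethylsilyl)oxy]-6-{[(triethylsilyl)oxy]methyl}cyclohex-1-en-1-yl trifluoromethanesulfonate | FC(F)(F)S(=O)(=O)OC1=CCC[C@@H](O[Si](CC)(CC)CC)[C@@]1(C)CO[Si](CC)(CC)CC | intermediate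
8 | methyl but-2-ynoate | CC#CC(=O)OC | starting material
9 | alkenylcopper: methyl (2Z)-2-cuprio-3-methylpenta-2,4-dienoate (not isolated) | C=C/C(C)=C(\[Cu])C(=O)OC | intermediate
10 | methyl (2E)-2,3-dimethylpenta-2,4-dienoate | C=C/C(C)=C(\C)C(=O)OC | intermediate
11 | (2E)-2,3-dimethylpenta-2,4-dien-1-ol | C=C/C(C)=C(\C)CO | intermediate
12 | bis-boryl adduct: 9-[(3E)-5-(9-borabicyclo[3.3.1]nonan-9-yloxy)-3,4-dimethylpent-3-en-1-yl]-9-borabicyclo[3.3.1]nonane (not isolated) | C(/C(C)=C(\C)CCB1C2CCCC1CCC2)OB1C2CCCC1CCC2 | intermediate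
13 | (2E)-2,3-dimethyl-5-[(5R,6R)-6-methyl-5-[(triethylsilyl)oxy]-6-{[(triethylsilyl)oxy]methyl}cyclohex-1-en-1-yl]pent-2-en-1-ol | OC/C(C)=C(\C)CCC1=CCC[C@@H](O[Si](CC)(CC)CC)[C@@]1(C)CO[Si](CC)(CC)CC | intermediate
14 | [(2S,3S)-2,3-dimethyl-3-{2-[(5R,6R)-6-methyl-5-[(triethylsilyl)oxy]-6-{[(triethylsilyl)oxy]methyl}cyclohex-1-en-1-yl]ethyl}oxiran-2-yl]methanol | OC[C@]1(C)O[C@@]1(C)CCC2=CCC[C@@H](O[Si](CC)(CC)CC)[C@@]2(C)CO[Si](CC)(CC)CC | intermediate
15 | (2R,3S)-2,3-dimethyl-3-{2-[(5R,6R)-6-methyl-5-[(triethylsilyl)oxy]-6-{[(triethylsilyl)oxy]methyl}cyclohex-1-en-1-yl]ethyl}oxirane-2-carbaldehyde | O=C[C@]1(C)O[C@@]1(C)CCC2=CCC[C@@H](O[Si](CC)(CC)CC)[C@@]2(C)CO[Si](CC)(CC)CC | intermediate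
16 | (2S,3S)-2-ethenyl-2,3-dimethyl-3-{2-[(5R,6R)-6-methyl-5-[(triethylsilyl)oxy]-6-{[(triethylsilyl)oxy]methyl}cyclohex-1-en-1-yl]ethyl}oxirane | C=C[C@]1(C)O[C@@]1(C)CCC2=CCC[C@@H](O[Si](CC)(CC)CC)[C@@]2(C)CO[Si](CC)(CC)CC | intermediate
17 | prop-2-yn-1-ol | C#CCO | starting material
18 | alkenylalane: {[(2E)-3-(dimethylalumanyl)-2-methylprop-2-en-1-yl]oxy}(dimethyl)alumane (not isolated) | C[Al](C)/C=C(\C)CO[Al](C)C | intermediate
19 | (2E)-3-iodo-2-methylprop-2-en-1-ol | OC/C(C)=C/I | intermediate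
20 | (2E)-3-iodo-2-methylprop-2-enal | O=C/C(C)=C/I | intermediate
21 | geranyl chloride, (2E)-1-chloro-3,7-dimethylocta-2,6-diene | ClC/C=C(\C)CCC=C(C)C | starting material
22 | geranylbarium chloride (not isolated) | Cl[Ba]C/C=C(\C)CCC=C(C)C | intermediate
23 | (1E,5E)-1-iodo-2,6,10-trimethylundeca-1,5,9-trien-3-ol (racemate) | I/C=C(\C)C(O)C/C=C(\C)CCC=C(C)C | intermediate
24 | (1E,5E)-1-iodo-2,6,10-trimethylundeca-1,5,9-trien-3-one | I/C=C(\C)C(=O)C/C=C(\C)CCC=C(C)C | intermediate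
25 | (1E,3R,5E)-1-iodo-2,6,10-trimethylundeca-1,5,9-trien-3-ol | I/C=C(\C)[C@H](O)C/C=C(\C)CCC=C(C)C | intermediate
26 | (1E,3R,5E)-1-iodo-2,6,10-trimethylundeca-1,5,9-trien-3-yl acetate | I/C=C(\C)[C@H](OC(C)=O)C/C=C(\C)CCC=C(C)C | intermediate
27 | alkylborane: 9-{2-[(2S,3S)-2,3-dimethyl-3-{2-[(5R,6R)-6-methyl-5-[(triethylsilyl)oxy]-6-{[(triethylsilyl)oxy]methyl}cyclohex-1-en-1-yl]ethyl}oxiran-2-yl]ethyl}-9-borabicyclo[3.3.1]nonane (not isolated) | C(C[C@]1(C)O[C@@]1(C)CCC2=CCC[C@@H](O[Si](CC)(CC)CC)[C@@]2(C)CO[Si](CC)(CC)CC)B1C2CCCC1CCC2 | intermediate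
28 | (3E,5R,7E)-1-[(2S,3S)-2,3-dimethyl-3-{2-[(5R,6R)-6-methyl-5-[(triethylsilyl)oxy]-6-{[(triethylsilyl)oxy]methyl}cyclohex-1-en-1-yl]ethyl}oxiran-2-yl]-4,8,12-trimethyltrideca-3,7,11-trien-5-yl acetate | CC(C)=CCC/C(C)=C/C[C@@H](OC(C)=O)/C(C)=C/CC[C@]1(C)O[C@@]1(C)CCC2=CCC[C@@H](O[Si](CC)(CC)CC)[C@@]2(C)CO[Si](CC)(CC)CC | intermediate
29 | bicyclic (decalin-type) C7 carbocation formed by C6–C11 bond formation, as its C10–O–AlMeCl2 aluminate; 6R,10S,11S, ring A silyl ethers unchanged (not isolated) | CC(C)=CCC/C(C)=C/C[C@@H](OC(C)=O)/C(C)=C/CC[C@@]1(C)[C@@H]2CC[C@@H](O[Si](CC)(CC)CC)[C@@](C)(CO[Si](CC)(CC)CC)[C+]2CC[C@]1(C)O[Al-](C)(Cl)Cl | intermediate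
30 | seco-aldehyde: 3-[(1R,2S,3S,6Z)-2-[(3E,5R,7E)-5-(acetyloxy)-4,8,12-trimethyltrideca-3,7,11-trien-1-yl]-3-hydroxy-2,3-dimethyl-6-{1-[(triethylsilyl)oxy]propan-2-ylidene}cyclohexyl]propanal, drawn as the free C10 alcohol (aluminium alkoxide in the flask; not isolated) | O=CCC[C@@H]1/C(=C(/C)CO[Si](CC)(CC)CC)CC[C@](C)(O)[C@@]1(C)CC/C=C(\C)[C@@H](C/C=C(\C)CCC=C(C)C)OC(C)=O | intermediate
31 | 3-[(1R,2S,3S,6Z)-2-[(3E,5R,7E)-5-(acetyloxy)-4,8,12-trimethyltrideca-3,7,11-trien-1-yl]-3-hydroxy-2,3-dimethyl-6-{1-[(triethylsilyl)oxy]propan-2-ylidene}cyclohexyl]propan-1-ol | OCCC[C@@H]1/C(=C(/C)CO[Si](CC)(CC)CC)CC[C@](C)(O)[C@@]1(C)CC/C=C(\C)[C@@H](C/C=C(\C)CCC=C(C)C)OC(C)=O | intermediate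
32 | 3-[(1R,2S,3S,6Z)-2-[(3E,5R,7E)-5-(acetyloxy)-4,8,12-trimethyltrideca-3,7,11-trien-1-yl]-3-hydroxy-2,3-dimethyl-6-{1-[(triethylsilyl)oxy]propan-2-ylidene}cyclohexyl]propyl acetate | CC(=O)OCCC[C@@H]1/C(=C(/C)CO[Si](CC)(CC)CC)CC[C@](C)(O)[C@@]1(C)CC/C=C(\C)[C@@H](C/C=C(\C)CCC=C(C)C)OC(C)=O | intermediate
33 | 3-[(1R,2S,3S,6Z)-2-[(3E,5R,7E)-5-(acetyloxy)-4,8,12-trimethyltrideca-3,7,11-trien-1-yl]-3-hydroxy-2,3-dimethyl-6-(1-oxopropan-2-ylidene)cyclohexyl]propyl acetate (CNP0146964.1) | CC(=O)OCCC[C@@H]1/C(=C(/C)C=O)CC[C@](C)(O)[C@@]1(C)CC/C=C(\C)[C@@H](C/C=C(\C)CCC=C(C)C)OC(C)=O | target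

**Step count and risks**

Total step count: 21. Longest linear sequence: 13 steps (steps 1–5, 8–11, 18–21).

The three steps most likely to fail:

Step 19 (cyclisation/fragmentation cascade). Risks are Meinwald-type rearrangement of the tetrasubstituted epoxide, capture of the epoxide by the C14 alkene of the side chain to give a cyclopentane, and proton loss from the C7 cation instead of fragmentation. The fallback sets out from 16 and comes back at 32. The cascade is run before the side chain is attached, on the vinyl epoxide 16, where the C11–O bond is allylic and ionises under the same Lewis acid with no side-chain alkene or acetate present. MeAlCl2 in CH2Cl2 at −78 °C gives the vinyl-substituted bicyclic carbocation F1, which fragments to the vinyl seco-aldehyde F2. NaBH4 reduction gives the vinyl diol F3, and acetylation (Ac2O, pyridine) gives the vinyl acetate F4. Hydroboration of F4 with 9-BBN to the alkylborane F5, then Pd(dppf)Cl2-catalysed coupling with 26, gives 32.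

Step 6 (stereoretentive methylation of the alkenylcopper). Warming can scramble the geometry through the allenoate and alkylation with MeI can be slow. The fallback sets out from 8 and comes back at 10. The alkenylcopper 9 is formed as before but quenched with iodine at −78 °C to give methyl (2Z)-2-iodo-3-methylpenta-2,4-dienoate F6. The methyl group is then introduced by Negishi coupling (MeZnCl, Pd(PPh3)4, THF, rt), which proceeds with retention and gives 10.

Step 14 (α-selective geranylation with the barium reagent). Preparation of active barium is demanding, and γ-attack or iodine–metal exchange would erode the yield. The fallback sets out from 21 (with 20) and comes back at 24, leaving out 23. Geranyl chloride 21 and PhSO2Na in DMF give geranyl phenyl sulfone F7. Deprotonation with n-BuLi at −78 °C gives the α-lithio sulfone F8, which adds through its α-carbon to aldehyde 20 to give the β-hydroxy sulfone F9 as a diastereomer mixture. Dess–Martin oxidation gives the β-keto sulfone F10, and reductive desulfonylation with SmI2 (THF/MeOH, −78 °C) gives enone 24.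

**Further compounds**

F1 | step 19 | bicyclic C7 carbocation from 16 (C11 vinyl analogue of 29, as its C10–O–AlMeCl2 aluminate) | C=C[C@@]1(C)[C@@H]2CC[C@@H](O[Si](CC)(CC)CC)[C@@](C)(CO[Si](CC)(CC)CC)[C+]2CC[C@]1(C)O[Al-](C)(Cl)Cl
F2 | step 19 | 3-[(1R,2S,3S,6Z)-2-ethenyl-3-hydroxy-2,3-dimethyl-6-{1-[(triethylsilyl)oxy]propan-2-ylidene}cyclohexyl]propanal | O=CCC[C@@H]1/C(=C(/C)CO[Si](CC)(CC)CC)CC[C@](C)(O)[C@@]1(C)C=C
F3 | step 19 | 3-[(1R,2S,3S,6Z)-2-ethenyl-3-hydroxy-2,3-dimethyl-6-{1-[(triethylsilyl)oxy]propan-2-ylidene}cyclohexyl]propan-1-ol | OCCC[C@@H]1/C(=C(/C)CO[Si](CC)(CC)CC)CC[C@](C)(O)[C@@]1(C)C=C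
F4 | step 19 | 3-[(1R,2S,3S,6Z)-2-ethenyl-3-hydroxy-2,3-dimethyl-6-{1-[(triethylsilyl)oxy]propan-2-ylidene}cyclohexyl]propyl acetate | CC(=O)OCCC[C@@H]1/C(=C(/C)CO[Si](CC)(CC)CC)CC[C@](C)(O)[C@@]1(C)C=C
F5 | step 19 | 9-BBN adduct of F4 at the terminal vinyl carbon | CC(=O)OCCC[C@@H]1/C(=C(/C)CO[Si](CC)(CC)CC)CC[C@](C)(O)[C@@]1(C)CCB1C2CCCC1CCC2
F6 | step 6 | methyl (2Z)-2-iodo-3-methylpenta-2,4-dienoate | C=C/C(C)=C(\I)C(=O)OC
F7 | step 14 | geranyl phenyl sulfone, {[(2E)-3,7-dimethylocta-2,6-dien-1-yl]sulfonyl}benzene | O=S(=O)(C/C=C(\C)CCC=C(C)C)c1ccccc1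
F8 | step 14 | α-lithio derivative of geranyl phenyl sulfone | [Li]C(/C=C(\C)CCC=C(C)C)S(=O)(=O)c1ccccc1
F9 | step 14 | (1E,5E)-1-iodo-2,6,10-trimethyl-4-(phenylsulfonyl)undeca-1,5,9-trien-3-ol (diastereomer mixture) | I/C=C(\C)C(O)C(/C=C(\C)CCC=C(C)C)S(=O)(=O)c1ccccc1
F10 | step 14 | (1E,5E)-1-iodo-2,6,10-trimethyl-4-(phenylsulfonyl)undeca-1,5,9-trien-3-one | I/C=C(\C)C(=O)C(/C=C(\C)CCC=C(C)C)S(=O)(=O)c1ccccc1
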